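The route cuts ring E of the bicyclo[2.2.2]octane (ketone carbon, its two methyl-bearing quaternary α-carbons, the bridgehead carrying the lactone CH2, the lactone α-carbon and the carbinol carbon) as a Diels–Alder ring. Its 1,3-dioxygenated O–C–C(Me)–C–O segment and the lactone carbonyl define a push–pull 2-silyloxydiene in a pre-formed cyclohexadiene (ring D, from a dearomatized phthalide phenol) and a tethered silyl enol ether. One-pot double conjugate hydrosilylation of a dienone–enal, then intramolecular [4+2] cycloaddition, forms both bonds to the vicinal quaternary carbons, closes ring C and, last, ring E, and sets three quaternary stereocentres. Rings A, B, D and F exist beforehand.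

Key step: step 16

Remarks: atom labels (C9, C12 …) count the heavy atoms of the target SMILES from left to right. Ring A = unsaturated δ-lactone; ring B = cyclohexane with the tertiary alcohol; ring C = cyclopentane; ring D = C12–C13–C14–C31–C30–C25; ring E = C14–C16–C18–C25–C30–C31; ring F = γ-lactone.
Assumption: compounds 1, 4 and 5 are purchased, and in step 3 whichever catalyst pseudoenantiomer gives the (S)-centre is used.

Step 1
Reactants: 1 methyl 5-bromo-2-hydroxy-3-methylbenzoate
Product: 2 methyl 5-bromo-3-methyl-2-[(triisopropylsilyl)oxy]benzoate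
Conditions: iPr3SiOTf, 2,6-lutidine, CH2Cl2, 0 °C to 23 °C
Reagents that add atoms: triisopropylsilyl trifluoromethanesulfonate, CC(C)[Si](OS(=O)(=O)C(F)(F)F)(C(C)C)C(C)C
Why: Silyl ether formation with the silyl triflate masks the hindered, hydrogen-bonded phenol for the magnesiation and the later nickel coupling; no stereocentre is formed.

Step 2
Reactants: 2 methyl 5-bromo-3-methyl-2-[(triisopropylsilyl)oxy]benzoate
Product: 3 4-bromo-6-methyl-7-[(triisopropylsilyl)oxy]-2-benzofuran-1(3H)-one
Conditions: TMPMgCl·LiCl, THF, −20 °C; CH2O (gas, from paraformaldehyde), −20 °C to 23 °C; H2O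
Reagents that add atoms: formaldehyde, C=O
Why: Directed ortho-magnesiation should occur at the only C–H flanked by the ester and the bromine, and the benzylic alkoxide formed on hydroxymethylation lactonizes onto the ester to give the phthalide.

Step 3
Reactants: 4 3-acetyloxolan-2-one (2-acetyl-γ-butyrolactone); 5 ethyl buta-2,3-dienoate
Product: 7 ethyl (2E)-3-[(3S)-3-acetyl-2-oxooxolan-3-yl]but-2-enoate, via but-3-enoate isomer 6 (not isolated)
Conditions: O-allyl-N-(9-anthracenylmethyl)cinchoninium or -cinchonidinium bromide (5 mol %, the appropriate pseudoenantiomer), K2CO3, toluene, −30 °C; then DBU (20 mol %), 23 °C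
Reagents that add atoms: none
Why: Phase-transfer-catalysed asymmetric Michael addition of the cyclic β-keto lactone to the central allene carbon should create the quaternary carbon (later C9) under control of the chiral ammonium ion pair, and base-mediated conjugation should give the (E)-enoate, whose ester is trans to the quaternary carbon.

Step 4
Reactants: 7 ethyl (2E)-3-[(3S)-3-acetyl-2-oxooxolan-3-yl]but-2-enoate
Product: 8 ethyl (2E)-3-[(3S)-3-(2-hydroxypropan-2-yl)-2-oxooxolan-3-yl]but-2-enoate
Conditions: MeMgBr, CeCl3, THF, −78 °C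
Reagents that add atoms: methylmagnesium bromide, C[Mg]Br
Why: Organocerium 1,2-addition should be selective for the ketone over the lactone and the hindered β,β-disubstituted enoate and mild enough to avoid retro-Claisen or retro-aldol cleavage; the new carbinol carbon (later C2) is not stereogenic.

Step 5
Reactants: 8 ethyl (2E)-3-[(3S)-3-(2-hydroxypropan-2-yl)-2-oxooxolan-3-yl]but-2-enoate
Product: 9 (3S)-3-[(2E)-4-hydroxybut-2-en-2-yl]-3-(2-hydroxypropan-2-yl)oxolan-2-ol (lactol, both anomers)
Conditions: iBu2AlH (5 equiv), CH2Cl2, −78 °C; aq. KNaC4H4O6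
Reagents that add atoms: none
Why: Hydride reduction at −78 °C should stop at the lactol (stable aluminium hemiacetal) while taking the enoate in 1,2-fashion to the (E)-allylic alcohol.

Step 6
Reactants: 9 lactol diol
Product: 10 (3S)-3-(2-hydroxypropan-2-yl)-3-{(2E)-4-[(triethylsilyl)oxy]but-2-en-2-yl}oxolan-2-ol (both anomers)
Conditions: Et3SiCl (1.05 equiv), imidazole, CH2Cl2, −40 °C
Reagents that add atoms: chlorotriethylsilane, CC[Si](Cl)(CC)CC
Why: Selective silylation should take the unhindered primary allylic alcohol well before the hemiacetal and the neopentyl tertiary hydroxyl.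

Step 7
Reactants: 10 silyl-protected lactol
Product: 11 (3S,4E)-3-ethenyl-3-(2-hydroxyethyl)-2,4-dimethyl-6-[(triethylsilyl)oxy]hex-4-en-2-ol
Conditions: Ph3PCH3Br, KOtBu (3 equiv each), THF, 0 °C
Reagents that add atoms: methylenetriphenylphosphorane (made in the flask), C=P(c1ccccc1)(c1ccccc1)c1ccccc1
Why: Wittig methylenation of the open hydroxy-aldehyde form of the lactol should unveil the vinyl group (C8) for the metathesis and the primary alcohol (C11) for the coupling, excess ylide at low temperature outrunning retro-aldol loss of acetone.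

Step 8
Reactants: 11 vinyl diol
Product: 12 (3S,4E)-3-(2-bromoethyl)-3-ethenyl-2,4-dimethyl-6-[(triethylsilyl)oxy]hex-4-en-2-ol
Conditions: CBr4, PPh3, CH2Cl2, 0 °C
Reagents that add atoms: carbon tetrabromide, BrC(Br)(Br)Br
Why: Appel bromination should convert only the primary alcohol, since the neopentyl tertiary hydroxyl does not react.

Step 9
Reactants: 12 primary bromide; 3 4-bromo-6-methyl-7-[(triisopropylsilyl)oxy]-2-benzofuran-1(3H)-one
Product: 13 4-{(3S,4E)-3-ethenyl-3-(2-hydroxypropan-2-yl)-4-methyl-6-[(triethylsilyl)oxy]hex-4-en-1-yl}-6-methyl-7-[(triisopropylsilyl)oxy]-2-benzofuran-1(3H)-one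
Conditions: NiI2 (10 mol %), 4,4′-di-tert-butyl-2,2′-bipyridine, NaI, pyridine, Zn, DMPU, 60 °C
Reagents that add atoms: none
Why: Nickel-catalysed reductive cross-electrophile coupling should join the aryl bromide (oxidative addition to zerovalent nickel) and the primary alkyl bromide (radical capture) without a preformed organometallic, so the free tertiary alcohol, the phthalide and both silyl ethers are tolerated and no favourable radical cyclization is open.

Step 10
Reactants: 13 coupled tertiary alcohol
Product: 14 2-[(3S,4E)-3-ethenyl-4-methyl-1-{6-methyl-1-oxo-7-[(triisopropylsilyl)oxy]-1,3-dihydro-2-benzofuran-4-yl}-6-[(triethylsilyl)oxy]hex-4-en-3-yl]propan-2-yl prop-2-enoate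
Conditions: LiN(SiMe3)2, THF, −78 °C; CH2=CHCOCl, −78 °C to 0 °C
Reagents that add atoms: acryloyl chloride, C=CC(=O)Cl
Why: O-Acylation of the lithium alkoxide of the only free hydroxyl should succeed despite the congestion because the alkoxide is far more nucleophilic than the neutral alcohol.

Step 11
Reactants: 14 acrylate
Product: 15 (5S)-6,6-dimethyl-5-(2-{6-methyl-1-oxo-7-[(triisopropylsilyl)oxy]-1,3-dihydro-2-benzofuran-4-yl}ethyl)-5-{(2E)-4-[(triethylsilyl)oxy]but-2-en-2-yl}-5,6-dihydro-2H-pyran-2-one
Conditions: second-generation Grubbs catalyst RuCl2(=CHPh)(PCy3)(H2IMes) (5 mol %), CH2Cl2, 40 °C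
Reagents that add atoms: none
Why: Ring-closing metathesis between the acrylate and the vinyl group on the quaternary carbon should close ring A, helped by the gem-dialkyl effect, while the hindered trisubstituted alkene does not compete.

Step 12
Reactants: 15 ring-A lactone silyl ether
Product: 16 (5S)-5-[(2E)-4-hydroxybut-2-en-2-yl]-6,6-dimethyl-5-(2-{6-methyl-1-oxo-7-[(triisopropylsilyl)oxy]-1,3-dihydro-2-benzofuran-4-yl}ethyl)-5,6-dihydro-2H-pyran-2-one
Conditions: PPTS, MeOH, 0 °C
Reagents that add atoms: none
Why: Mild acid methanolysis should remove the primary triethylsilyl ether while the hindered aryl triisopropylsilyl ether and both lactones survive.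

Step 13
Reactants: 16 allylic alcohol
Product: 17 (5R)-5-[(2S,3S)-3-(hydroxymethyl)-2-methyloxiran-2-yl]-6,6-dimethyl-5-(2-{6-methyl-1-oxo-7-[(triisopropylsilyl)oxy]-1,3-dihydro-2-benzofuran-4-yl}ethyl)-5,6-dihydro-2H-pyran-2-one
Conditions: Ti(OiPr)4 (10 mol %), L-(+)-diethyl tartrate (12 mol %), tBuOOH, 4 Å molecular sieves, CH2Cl2, −20 °C
Reagents that add atoms: tert-butyl hydroperoxide, CC(C)(C)OO
Why: Sharpless asymmetric epoxidation of the (E)-3,3-disubstituted allylic alcohol with the L-(+)-tartrate should deliver oxygen under reagent control to the face that gives the (2S,3S)-epoxy alcohol (as with geraniol), setting C21 and C22.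

Step 14
Reactants: 17 epoxy alcohol
Product: 19 (2E)-3-[(2S,3S)-3-{(3R)-2,2-dimethyl-6-oxo-3-(2-{6-methyl-1-oxo-7-[(triisopropylsilyl)oxy]-1,3-dihydro-2-benzofuran-4-yl}ethyl)-3,6-dihydro-2H-pyran-3-yl}-3-methyloxiran-2-yl]-2-methylprop-2-enal, via epoxy aldehyde 18 (not isolated)
Conditions: Dess–Martin periodinane, CH2Cl2, 0 °C; then Ph3P=C(CH3)CHO, 23 °C
Reagents that add atoms: 2-(triphenylphosphoranylidene)propanal, CC(C=O)=P(c1ccccc1)(c1ccccc1)c1ccccc1
Why: Dess–Martin oxidation followed in the same flask by Wittig olefination with the stabilized formyl ylide should give the (E)-γ,δ-epoxy enal without isolating the epimerizable epoxy aldehyde.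

Step 15
Reactants: 19 γ,δ-epoxy enal
Product: 21 spirodienone (rings A, B, D and F present; C9 S, C12 S, C21 R, C22 R), via phenol 20 (not isolated)
Conditions: Bu4NF, AcOH, THF, 0 °C; then Pd(PPh3)4 (10 mol %), THF, 23 °C, 0.005 M
Reagents that add atoms: none
Why: After fluoride frees the phenol, zerovalent palladium should ionize the vinyl epoxide with inversion to a π-allyl complex whose alkoxide deprotonates the phenol, and the phenoxide para carbon (C12) then attacks the allyl terminus next to the carbinol anti to palladium (6-exo intramolecular Tsuji–Trost ipso-alkylation, net retention at C21, closing ring B), the chair transition state keeping the CMe2O arm of ring A equatorial and turning the lactone-bearing edge of the arene away from the axial methyl, which sets C12.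

Step 16
Reactants: 21 spirodienone
Product: 23 cycloadduct (target skeleton; C16 as CH–OSiEt3, C30=C31 as silyl enol ether), via bis-silyl ether 22 (not isolated)
Conditions: RhCl(PPh3)3 (5 mol %), Et3SiH (2.3 equiv), toluene, 50 °C; then 150 °C, sealed tube
Reagents that add atoms: triethylsilane, CC[SiH](CC)CC
Why: Rhodium-catalysed 1,4-hydrosilylation should turn the enal into a silyl enol ether and the methyl-substituted enone arm of the cross-conjugated dienone into the 2-silyloxy-1,3-diene C14=C31(OSi)–C30=C25, because the other arm is fully substituted at its β-carbon C25 and the unsaturated lactone is much less reactive than an enone or enal. On heating, the tethered enol ether should add across the diene in an intramolecular Diels–Alder reaction, the closest known type being isotwistane-forming cycloadditions of cyclohexadienes with a three-atom tether; both bond pairs are polarity matched (nucleophilic C18 to the acrylate-like C25, nucleophilic C14 to the oxygen-bearing C16). Ring C closes through the leading C18–C25 bond, five-membered and exo with respect to the tether, and ring E is completed last by the C14–C16 bond as the six-membered [4+2] ring. The quaternary stereocentres C14, C18 and C25 follow from suprafacial addition to the diene face that carries the tether, which C12 and C21 dictate, whereas C16 depends on enol ether geometry and is erased by the later oxidation. Regiochemistry needs no control because the tether reaches only C25, and the chemoselectivity of the hydrosilylation rests on the reactivity order aldehyde and ketone over ester.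

Step 17
Reactants: 23 cycloadduct
Product: 25 31-oxo compound (target with a ketone in place of the C31 carbinol; C30 epimerizable), via hydroxy diketone 24 (not isolated)
Conditions: CrO3, H2SO4, H2O, acetone, 0 °C
Reagents that add atoms: none
Why: Jones oxidation should hydrolyse the silyl enol ether to the β-keto lactone, cleave the secondary silyl ether and oxidize the freed hindered alcohol at C16 to the ketone in one operation, the tertiary alcohol being inert.

Step 18
Reactants: 25 31-oxo compound
Product: 26 target CNP0360620.2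
Conditions: Zn(BH4)2, Et2O, −78 °C to −30 °C
Reagents that add atoms: none
Why: In this chelation-controlled reduction zinc should bridge the C31 carbonyl with the lactone carbonyl and the C16 ketone on the ketone-bridge flank, so hydride enters C31 from the CH2-bridge face of the epimerizable β-keto lactone and gives the alcohol cis to the lactone carbonyl (C30 and C31 as in the target), while the ketone between two quaternary carbons is too hindered to react.

Compound list
1 | methyl 5-bromo-2-hydroxy-3-methylbenzoate | COC(=O)c1cc(Br)cc(C)c1O | starting material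
2 | methyl 5-bromo-3-methyl-2-[(triisopropylsilyl)oxy]benzoate | COC(=O)c1cc(Br)cc(C)c1O[Si](C(C)C)(C(C)C)C(C)C | intermediate
3 | 4-bromo-6-methyl-7-[(triisopropylsilyl)oxy]-2-benzofuran-1(3H)-one | O=C1OCc2c(Br)cc(C)c(O[Si](C(C)C)(C(C)C)C(C)C)c12 | intermediate
4 | 3-acetyloxolan-2-one (2-acetyl-γ-butyrolactone) | CC(=O)C1CCOC1=O | starting material
5 | ethyl buta-2,3-dienoate | CCOC(=O)C=C=C | starting material
6 | ethyl 3-[(3S)-3-acetyl-2-oxooxolan-3-yl]but-3-enoate | CCOC(=O)CC(=C)[C@]1(C(C)=O)CCOC1=O | intermediate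
7 | ethyl (2E)-3-[(3S)-3-acetyl-2-oxooxolan-3-yl]but-2-enoate | CCOC(=O)/C=C(\C)[C@]1(C(C)=O)CCOC1=O | intermediate
8 | ethyl (2E)-3-[(3S)-3-(2-hydroxypropan-2-yl)-2-oxooxolan-3-yl]but-2-enoate | CCOC(=O)/C=C(\C)[C@]1(C(C)(C)O)CCOC1=O | intermediate
9 | (3S)-3-[(2E)-4-hydroxybut-2-en-2-yl]-3-(2-hydroxypropan-2-yl)oxolan-2-ol, both anomers | OC/C=C(\C)[C@]1(C(C)(C)O)CCOC1O | intermediate
10 | (3S)-3-(2-hydroxypropan-2-yl)-3-{(2E)-4-[(triethylsilyl)oxy]but-2-en-2-yl}oxolan-2-ol, both anomers | CC[Si](CC)(CC)OC/C=C(\C)[C@]1(C(C)(C)O)CCOC1O | intermediate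
11 | (3S,4E)-3-ethenyl-3-(2-hydroxyethyl)-2,4-dimethyl-6-[(triethylsilyl)oxy]hex-4-en-2-ol | CC[Si](CC)(CC)OC/C=C(\C)[C@](C=C)(C(C)(C)O)CCO | intermediate
12 | (3S,4E)-3-(2-bromoethyl)-3-ethenyl-2,4-dimethyl-6-[(triethylsilyl)oxy]hex-4-en-2-ol | CC[Si](CC)(CC)OC/C=C(\C)[C@](C=C)(C(C)(C)O)CCBr | intermediate
13 | 4-{(3S,4E)-3-ethenyl-3-(2-hydroxypropan-2-yl)-4-methyl-6-[(triethylsilyl)oxy]hex-4-en-1-yl}-6-methyl-7-[(triisopropylsilyl)oxy]-2-benzofuran-1(3H)-one | CC[Si](CC)(CC)OC/C=C(\C)[C@](C=C)(C(C)(C)O)CCc1cc(C)c(O[Si](C(C)C)(C(C)C)C(C)C)c2C(=O)OCc12 | intermediate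
14 | 2-[(3S,4E)-3-ethenyl-4-methyl-1-{6-methyl-1-oxo-7-[(triisopropylsilyl)oxy]-1,3-dihydro-2-benzofuran-4-yl}-6-[(triethylsilyl)oxy]hex-4-en-3-yl]propan-2-yl prop-2-enoate | CC[Si](CC)(CC)OC/C=C(\C)[C@](C=C)(C(C)(C)OC(=O)C=C)CCc1cc(C)c(O[Si](C(C)C)(C(C)C)C(C)C)c2C(=O)OCc12 | intermediate
15 | (5S)-6,6-dimethyl-5-(2-{6-methyl-1-oxo-7-[(triisopropylsilyl)oxy]-1,3-dihydro-2-benzofuran-4-yl}ethyl)-5-{(2E)-4-[(triethylsilyl)oxy]but-2-en-2-yl}-5,6-dihydro-2H-pyran-2-one | CC[Si](CC)(CC)OC/C=C(\C)[C@@]1(C=CC(=O)OC1(C)C)CCc1cc(C)c(O[Si](C(C)C)(C(C)C)C(C)C)c2C(=O)OCc12 | intermediate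
16 | (5S)-5-[(2E)-4-hydroxybut-2-en-2-yl]-6,6-dimethyl-5-(2-{6-methyl-1-oxo-7-[(triisopropylsilyl)oxy]-1,3-dihydro-2-benzofuran-4-yl}ethyl)-5,6-dihydro-2H-pyran-2-one | OC/C=C(\C)[C@@]1(C=CC(=O)OC1(C)C)CCc1cc(C)c(O[Si](C(C)C)(C(C)C)C(C)C)c2C(=O)OCc12 | intermediate
17 | (5R)-5-[(2S,3S)-3-(hydroxymethyl)-2-methyloxiran-2-yl]-6,6-dimethyl-5-(2-{6-methyl-1-oxo-7-[(triisopropylsilyl)oxy]-1,3-dihydro-2-benzofuran-4-yl}ethyl)-5,6-dihydro-2H-pyran-2-one | OC[C@@H]1O[C@@]1(C)[C@@]2(C=CC(=O)OC2(C)C)CCc3cc(C)c(O[Si](C(C)C)(C(C)C)C(C)C)c4C(=O)OCc34 | intermediate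
18 | (2R,3S)-3-[(3R)-2,2-dimethyl-6-oxo-3-(2-{6-methyl-1-oxo-7-[(triisopropylsilyl)oxy]-1,3-dihydro-2-benzofuran-4-yl}ethyl)-3,6-dihydro-2H-pyran-3-yl]-3-methyloxirane-2-carbaldehyde (same spatial arrangement as 17) | O=C[C@@H]1O[C@@]1(C)[C@@]2(C=CC(=O)OC2(C)C)CCc3cc(C)c(O[Si](C(C)C)(C(C)C)C(C)C)c4C(=O)OCc34 | intermediate
19 | (2E)-3-[(2S,3S)-3-{(3R)-2,2-dimethyl-6-oxo-3-(2-{6-methyl-1-oxo-7-[(triisopropylsilyl)oxy]-1,3-dihydro-2-benzofuran-4-yl}ethyl)-3,6-dihydro-2H-pyran-3-yl}-3-methyloxiran-2-yl]-2-methylprop-2-enal | O=C/C(C)=C/[C@@H]1O[C@@]1(C)[C@@]2(C=CC(=O)OC2(C)C)CCc3cc(C)c(O[Si](C(C)C)(C(C)C)C(C)C)c4C(=O)OCc34 | intermediate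
20 | free phenol of 19 (7-hydroxyphthalide in place of the silyl ether) | O=C/C(C)=C/[C@@H]1O[C@@]1(C)[C@@]2(C=CC(=O)OC2(C)C)CCc3cc(C)c(O)c4C(=O)OCc34 | intermediate
21 | spirodienone: ring B cyclohexane spiro-fused at C9 (S) to ring A and at C12 (S) to the 6-methylcyclohexa-2,5-dienone that shares its other double bond with the butenolide (ring F); C22 (R) carries methyl and OH, C21 (R) carries the (1E)-2-methyl-3-oxoprop-1-enyl group | CC1(C)OC(=O)C=C[C@]12CC[C@]3(C=C(C)C(=O)C4=C3COC4=O)[C@@H](/C=C(\C)C=O)[C@@]2(C)O | intermediate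
22 | bis(triethylsilyl) ether of 21: ring D as the 2-silyloxy-1,3-diene C14=C31(OSiEt3)–C30=C25, side chain as CH2–C(CH3)=CH–OSiEt3 (E/Z mixture) | CC1(C)OC(=O)C=C[C@]12CC[C@]3(CC(C)=C(O[Si](CC)(CC)CC)C4=C3COC4=O)[C@@H](CC(C)=CO[Si](CC)(CC)CC)[C@@]2(C)O | intermediate
23 | cycloadduct: target skeleton with C16 as CH–OSiEt3 (both epimers) and C30=C31 as the triethylsilyl enol ether of the β-keto lactone; C9, C12, C14, C18, C21, C22, C25 as in 26 | CC1(C)OC(=O)C=C[C@]12CC[C@]13C[C@]4(C)C(O[Si](CC)(CC)CC)[C@](C)(C[C@H]1[C@@]2(C)O)[C@]31COC(=O)C1=C4O[Si](CC)(CC)CC | intermediate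
24 | hydroxy diketone: target skeleton with C16 as CH–OH (both epimers) and C31 as ketone (C30 epimerizable) | CC1(C)OC(=O)C=C[C@]12CC[C@]13C[C@]4(C)C(O)[C@](C)(C[C@H]1[C@@]2(C)O)[C@]31COC(=O)C1C4=O | intermediate
25 | 31-oxo compound: target with a ketone in place of the C31 carbinol (C30 epimerizable) | CC1(C)OC(=O)C=C[C@]12CC[C@]13C[C@]4(C)C(=O)[C@](C)(C[C@H]1[C@@]2(C)O)[C@]31COC(=O)C1C4=O | intermediate
26 | CNP0360620.2 (C9 S, C12 S, C14 S, C18 R, C21 R, C22 R, C25 R, C30 R, C31 R) | CC1(C)OC(=O)C=C[C@]12CC[C@]13C[C@]4(C)C(=O)[C@](C)(C[C@H]1[C@@]2(C)O)[C@]31COC(=O)[C@H]1[C@H]4O | target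

Total step count: 18. Longest linear sequence: 16 steps (steps 3 to 18, from 4).

Steps most likely to fail

Step 16. The cycloaddition has to join two fully substituted carbons (C18–C25), and at 150 °C loss of the silyl groups or reversal of the first bond could outrun ring closure. The fallback sets out from 21 and comes back at 24, making the two bonds one at a time by polar reductive cyclizations. Treatment of 21 with [(Ph3P)CuH]6 (one hydride equivalent, toluene, −40 °C) should reduce the enal in 1,4-fashion, and the copper enolate should close ring C by Michael addition to C25 (reductive Michael cyclization) to give tricyclic aldehyde F1. A second portion of [(Ph3P)CuH]6 (toluene, 0 °C) should reduce the remaining C13=C14 enone, and the enolate at C14 should add to the neopentyl aldehyde (reductive aldol cyclization, closing ring E) to give 24, which is oxidized under the conditions of step 17.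

Step 15. The electron-poor phenoxide may attack the π-allyl complex slowly, so that the palladium alkoxide closes to a dihydrofuran or adds to C25, and facial selectivity at the spiro carbon C12 may erode. The fallback sets out from 19 and comes back at 21, replacing palladium catalysis by a classical alkylative dearomatization with two successive inversions. MgBr2·OEt2 (Et2O, −20 °C) should open the vinyl epoxide at the allylic carbon with inversion to bromohydrin F2. Silylation of the tertiary hydroxyl (Et3SiOTf, 2,6-lutidine, CH2Cl2, −78 °C) gives silyl ether F3, which blocks re-closure to the epoxide. CsF (DMF, 0 °C) should then cleave the aryl silyl ether, and the phenoxide should displace the bromide through its para carbon (intramolecular SN2 ipso-alkylation, second inversion) to give spirodienone silyl ether F4. HF·pyridine (THF, 0 °C) returns 21.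

Step 18. Hydride may enter C31 from the ketone-bridge face, which gives poor facial selectivity at C31 and, through the epimerizable β-keto lactone, at C30. The fallback sets out from 25 and comes back at 26, replacing kinetic control by thermodynamic redox equilibration. Unselective reduction (NaBH4, MeOH, −40 °C) should give 26 together with bis-epimeric alcohol F5. Heating the mixture with Al(OiPr)3 in iPrOH and toluene (80 °C) allows reversible Meerwein–Ponndorf–Verley and Oppenauer hydride transfer through 25, whose C30 epimerizes freely, and should funnel the material to 26, the isomer whose hydroxyl is hydrogen-bonded to the C16 ketone.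

Further compounds
F1 | step 16 | tricyclic aldehyde: rings A, B, C, D and F closed, C18 bearing methyl and CHO, C13=C14 enone and β-keto lactone retained (C30 epimerizable) | CC1(C)OC(=O)C=C[C@]12CC[C@]13C=C(C)C(=O)C4[C@]3(COC4=O)[C@](C)(C=O)C[C@H]1[C@@]2(C)O
F2 | step 15 | bromohydrin from 19: allylic bromide at C21 (inverted), tertiary OH at C22 | O=C/C(C)=C/[C@@H](Br)[C@@](C)(O)[C@@]1(C=CC(=O)OC1(C)C)CCc1cc(C)c(O[Si](C(C)C)(C(C)C)C(C)C)c2C(=O)OCc12
F3 | step 15 | triethylsilyl ether of F2 at the tertiary hydroxyl | O=C/C(C)=C/[C@@H](Br)[C@@](C)(O[Si](CC)(CC)CC)[C@@]1(C=CC(=O)OC1(C)C)CCc1cc(C)c(O[Si](C(C)C)(C(C)C)C(C)C)c2C(=O)OCc12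
F4 | step 15 | triethylsilyl ether of 21 at the tertiary hydroxyl | CC1(C)OC(=O)C=C[C@]12CC[C@]3(C=C(C)C(=O)C4=C3COC4=O)[C@@H](/C=C(\C)C=O)[C@@]2(C)O[Si](CC)(CC)CC
F5 | step 18 | C30,C31-bis-epimer of 26 | CC1(C)OC(=O)C=C[C@]12CC[C@]13C[C@]4(C)C(=O)[C@](C)(C[C@H]1[C@@]2(C)O)[C@]31COC(=O)[C@@H]1[C@@H]4O
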